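The γ‑lactone (O–C7–C8–C17–C19, briarane numbering) is read as the Baeyer–Villiger product of a cyclobutanone. A ketene–enol ether [2+2] cycloaddition between vinylketene and a (Z)‑silyl enol ether carried by an enantiopure cyclohexene (ring A, from a catalytic asymmetric Diels–Alder reaction) forms C19–C17 and C7–C8 at once and sets C7, C8 and C17. C8, later the tertiary alcohol, is the enol ether carbon and C19 the ketene carbonyl. Oxygen insertion between C19 and C7, ring‑closing metathesis of the C7 vinyl group onto an isopropenyl side chain (ten‑membered ring, C5=C6) and desilylation finish the synthesis.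

Key step: step 15

Remark: briarane numbering is used (C1 quaternary ring carbon with CH3‑15; C2 and C9 the acetoxy carbons; C5=C6 the macrocyclic olefin with CH3‑16; C7–O–C19(=O)–C17(CH3‑18)–C8(OH) the lactone; C10–C14 the rest of ring A with CH3‑20 on C11 and OH on C12; β is the face of CH3‑15); compounds 1, 3, 5, 11 and 23 are taken as commercial, and the sense of induction of the Diels–Alder catalyst and of the two reagent‑controlled reductions is assigned from the accepted models for these catalysts.

Step 1
Reactants: 1 pent-1-en-3-one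
Product: 2 (Z)-3-(tert-butyldimethylsilyloxy)penta-1,3-diene
Conditions: TBSOTf, Et3N, CH2Cl2, 0 °C
Reagents that add atoms: tert-butyldimethylsilyl triflate, CC(C)(C)[Si](C)(C)OS(=O)(=O)C(F)(F)F
Why: Soft enolisation of the only enolisable position (the ethyl CH2) followed by O‑silylation should give the silyl dienol ether, the (Z) isomer (CH3 cis to OSi) being the usual product of this silyl enol ether formation.

Step 2
Reactants: 2 (Z)-3-(tert-butyldimethylsilyloxy)penta-1,3-diene; 3 ethyl (E)-3-methyl-4-oxobut-2-enoate
Product: 4 Diels–Alder adduct (ring A with C12 silyl enol ether)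
Conditions: (R)-3,3-diphenyl-1-(2-methylphenyl)tetrahydro-1H,3H-pyrrolo[1,2-c][1,3,2]oxazaborole (20 mol %), HNTf2 (20 mol %), CH2Cl2, −78 to −40 °C
Reagents that add atoms: none
Why: Enantioselective Diels–Alder reaction under oxazaborolidinium catalysis: the nucleophilic CH(CH3) terminus of the 2‑silyloxydiene bonds to the β‑carbon (C10) of the acid‑bound enal, the exo‑formyl/endo‑ester transition state with the (Z)‑diene places CH3‑20, the ester and CH3‑15 all cis, and the catalyst shields one enal face to set C1, C10 and C11.

Step 3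
Reactants: 4 Diels–Alder adduct; 5 4-bromo-2-methylbut-1-ene
Product: 7 hydroxy ester (C2 epimers), via 3-methylbut-3-enylmagnesium bromide 6 (not isolated)
Conditions: 5, Mg, THF, rt; then 4, THF, −78 °C; NH4Cl (aq)
Reagents that add atoms: none
Why: Grignard addition should be chemoselective for the aldehyde over the hindered ester at low temperature; the C2 configuration is not controlled here and is erased in step 4.

Step 4
Reactants: 7 hydroxy ester (C2 epimers)
Product: 8 keto ester
Conditions: Dess–Martin periodinane, NaHCO3, CH2Cl2, 0 °C to rt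
Reagents that add atoms: none
Why: Dess–Martin oxidation converts the secondary alcohol into the C2 ketone under buffered conditions that spare the silyl enol ether and the isopropenyl group.

Step 5
Reactants: 8 keto ester
Product: 10 trans-fused lactone, via (2R)-hydroxy ester 9 (not isolated)
Conditions: (S)-1-methyl-3,3-diphenyltetrahydro-1H,3H-pyrrolo[1,2-c][1,3,2]oxazaborole (20 mol %), catecholborane, toluene, −78 to −40 °C; MeOH; then DBU (cat.), toluene, 60 °C
Reagents that add atoms: none
Why: Corey–Bakshi–Shibata reduction, in which the catalyst distinguishes the quaternary C1 flank (large) from the CH2 flank (small), should give the (2R)‑alcohol under reagent control (catecholborane avoids hydroboration of the alkene), and base‑promoted transesterification then closes the γ‑lactone, which masks O2 and prepares C9 for a single addition.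

Step 6
Reactants: 10 trans-fused lactone; 11 1-propynyllithium
Product: 12 hydroxy ynone
Conditions: THF, −78 °C; NH4Cl (aq)
Reagents that add atoms: none
Why: Addition of an alkynyllithium to a lactone stops at the hemiketal alkoxide, which opens on work‑up to the ynone at C9 and frees the 2‑hydroxyl (lactone‑to‑ynone acylation).

Step 7
Reactants: 12 hydroxy ynone
Product: 13 2-O-acetyl ynone
Conditions: Ac2O, pyridine, 4-(dimethylamino)pyridine (cat.), CH2Cl2, rt
Reagents that add atoms: acetic anhydride, CC(=O)OC(C)=O
Why: Nucleophile‑catalysed acetylation of the only free hydroxyl installs the C2 acetate of the target.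

Step 8
Reactants: 13 2-O-acetyl ynone
Product: 14 (9R)-propargylic alcohol
Conditions: Ru[(R,R)-TsNCH(Ph)CH(Ph)NH](η6-p-cymene) (2 mol %), i-PrOH, rt
Reagents that add atoms: none
Why: Noyori‑type asymmetric transfer hydrogenation of an α,β‑acetylenic ketone is reagent‑controlled (alkynyl versus branched alkyl flank), and the (R,R) catalyst should give the (9R)‑alcohol without base, so C10 is not epimerised.

Step 9
Reactants: 14 (9R)-propargylic alcohol
Product: 15 9-O-Boc carbonate
Conditions: Boc2O, 4-(dimethylamino)pyridine (cat.), MeCN, rt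
Reagents that add atoms: di-tert-butyl dicarbonate, CC(C)(C)OC(=O)OC(=O)OC(C)(C)C
Why: Carbonate formation protects O9 through the C12 inversion and provides the internal oxygen nucleophile for step 13.

Step 10
Reactants: 15 9-O-Boc carbonate
Product: 16 enone (C12 ketone, C13=C14)
Conditions: Pd(OAc)2 (1.1 equiv), MeCN, rt
Reagents that add atoms: none
Why: Saegusa–Ito oxidation of the C12=C13 silyl enol ether through the oxa‑π‑allyl complex of divalent palladium and β‑hydride elimination should give the C13=C14 enone regiospecifically.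

Step 11
Reactants: 16 enone
Product: 17 (12S)-allylic alcohol (12-epi)
Conditions: NaBH4, CeCl3·7H2O, MeOH, −78 °C
Reagents that add atoms: none
Why: Luche 1,2‑reduction: hydride is expected to add from the α face, away from CH3‑20 and the C9 side chain on the β face, so the hydroxyl should end β (12S) and is corrected in step 12.

Step 12
Reactants: 17 (12S)-allylic alcohol
Product: 19 (12R)-allylic alcohol, via (12R)-formate 18 (not isolated)
Conditions: HCO2H, PPh3, DIAD, THF, 0 °C to rt; then NaHCO3, MeOH, rt
Reagents that add atoms: formic acid, O=CO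
Why: Mitsunobu reaction: SN2 displacement of the activated allylic alcohol by formate inverts C12 to the required α‑hydroxyl configuration, and the formate, far more labile than the acetate and the Boc carbonate, is removed by bicarbonate methanolysis.

Step 13
Reactants: 19 (12R)-allylic alcohol
Product: 20 (Z)-alkylidene cyclic carbonate
Conditions: Ph3PAuNTf2 (2 mol %), CH2Cl2, rt
Reagents that add atoms: none
Why: Cyclisation of a tert‑butyl propargylic carbonate catalysed by monovalent gold: 5‑exo‑dig anti attack of the carbonyl oxygen on the activated alkyne, loss of isobutene and protodeauration should place O8 on C8 cis to CH3‑18, and the trans‑disposed 12‑hydroxyl cannot reach the alkyne.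

Step 14
Reactants: 20 (Z)-alkylidene cyclic carbonate
Product: 22 (Z)-silyl enol ether, via dilithium alkoxide-enolate 21 (not isolated)
Conditions: MeLi (2.0 equiv), THF, −78 °C; then Et3SiOTf, −78 to −40 °C; Et3N, NaHCO3 (aq)
Reagents that add atoms: methyllithium, [Li]C; triethylsilyl triflate, CC[Si](CC)(CC)OS(=O)(=O)C(F)(F)F
Why: Organolithium cleavage of an enol carbonate: after deprotonation of the 12‑hydroxyl, methyllithium adds to the strained carbonate carbonyl and the tetrahedral intermediate expels the enolate, so the carbonate carbon becomes the C9 acetate and the regio‑ and geometrically defined (Z)‑enolate is released, which the silyl triflate traps on oxygen together with the C12 alkoxide.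

Step 15
Reactants: 22 (Z)-silyl enol ether; 23 (E)-but-2-enoyl chloride
Product: 25 cyclobutanone, via vinylketene 24 (not isolated)
Conditions: 23 (slow addition), Et3N, CH2Cl2, 40 °C
Reagents that add atoms: none
Why: Triethylamine dehydrochlorinates 23 to vinylketene 24, whose electrophilic carbonyl carbon C19 bonds to the nucleophilic β‑carbon C17 of the silyl enol ether while the ketene α‑carbon C7 bonds to the oxygen‑bearing C8, either as an orthogonal [π2s+π2a] cycloaddition or through a short‑lived zwitterion (C19–C17 first, then 4‑exo collapse of the enolate carbon C7 onto the silyloxycarbenium C8); the closest known reaction is the Staudinger‑type ketene–enol ether [2+2] route to 3‑oxycyclobutanones. The only ring closed is the four‑membered ketone, formed by intermolecular cycloaddition across C8=C17 and not by cyclisation of a tether. C17 follows from suprafacial addition to the (Z)‑enol ether (CH3‑18 cis to O8); C8 is controlled by the C9 stereocentre, the ketene approaching anti to ring A with C9–H turned toward the bulky silyloxy group (A(1,2) strain) and the acetoxy group inside (inside‑alkoxy model); C7 should end with the vinyl group cis to the silyloxy group, because the all‑cis 2,4‑disubstituted cyclobutanone (both α‑substituents trans to the large C9 substituent) is the more stable epimer and is reachable by enolisation under the amine. The step needs chemoselectivity for the electron‑rich enol ether over the isopropenyl and cyclohexene double bonds, [2+2] rather than [4+2] reactivity of the vinylketene and C19‑to‑C17 regiochemistry, all secured by the polarity match between the ketene carbonyl carbon and the enol ether β‑carbon. Slow addition of 23 keeps the ketene concentration low and limits dimerisation.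

Step 16
Reactants: 25 cyclobutanone
Product: 26 γ-lactone with 7-vinyl group
Conditions: H2O2 (30% aq), Na2HPO4, CF3CH2OH, 0 °C to rt
Reagents that add atoms: hydrogen peroxide, OO
Why: Baeyer–Villiger oxidation of the strained cyclobutanone: the allylic C7 should migrate with retention in preference to C17, placing oxygen between C7 and C19, and these peracid‑free conditions should leave the alkenes and silyl ethers intact.

Step 17
Reactants: 26 γ-lactone with 7-vinyl group
Product: 27 bis(triethylsilyl) ether of the target
Conditions: RuCl2(=CH-C6H4-2-O-i-Pr)(H2IMes) (second-generation Hoveyda–Grubbs catalyst, H2IMes = 1,3-dimesitylimidazolidin-2-ylidene, 10 mol %), toluene (0.5 mM), 100 °C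
Reagents that add atoms: none
Why: Ring‑closing metathesis between the C7 vinyl group and the isopropenyl terminus at high dilution closes the ten‑membered ring at C5=C6, and the trans‑fused ring A and lactone together with the lower strain of the in‑ring cis arrangement should favour the (5Z) trisubstituted olefin.

Step 18
Reactants: 27 bis(triethylsilyl) ether of the target
Product: 28 CNP0222085.1
Conditions: HF·pyridine, pyridine, THF, 0 °C to rt
Reagents that add atoms: none
Why: Fluoride‑mediated desilylation should remove the secondary allylic and the tertiary triethylsilyl ethers while the two acetates and the lactone survive the buffered acidic medium.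

Compound list

1 | pent-1-en-3-one (ethyl vinyl ketone) | CCC(=O)C=C | starting material
2 | (Z)-3-(tert-butyldimethylsilyloxy)penta-1,3-diene (CH3 cis to OSi) | C/C=C(/C=C)O[Si](C)(C)C(C)(C)C | intermediate
3 | ethyl (E)-3-methyl-4-oxobut-2-enoate | CCOC(=O)/C=C(\C)C=O | starting material
4 | Diels–Alder adduct: ethyl 6-formyl-2,6-dimethyl-3-(tert-butyldimethylsilyloxy)cyclohex-3-ene-1-carboxylate, ester cis to both methyl groups and trans to formyl (1S,10S,11R) | CCOC(=O)[C@H]1[C@@H](C)C(O[Si](C)(C)C(C)(C)C)=CC[C@]1(C)C=O | intermediate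
5 | 4-bromo-2-methylbut-1-ene | C=C(C)CCBr | starting material
6 | 3-methylbut-3-enylmagnesium bromide | C=C(C)CC[Mg]Br | intermediate
7 | hydroxy ester: 4 with the formyl group turned into CH(OH)CH2CH2C(CH3)=CH2 (C2 epimer mixture) | CCOC(=O)[C@H]1[C@@H](C)C(O[Si](C)(C)C(C)(C)C)=CC[C@]1(C)C(O)CCC(C)=C | intermediate
8 | keto ester: C2 ketone | CCOC(=O)[C@H]1[C@@H](C)C(O[Si](C)(C)C(C)(C)C)=CC[C@]1(C)C(=O)CCC(C)=C | intermediate
9 | (2R)-hydroxy ester | CCOC(=O)[C@H]1[C@@H](C)C(O[Si](C)(C)C(C)(C)C)=CC[C@]1(C)[C@H](O)CCC(C)=C | intermediate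
10 | trans-fused γ-lactone (O2–C9=O) on ring A, silyl enol ether retained (1S,2R,10S,11R) | O=C1[C@H]2[C@@H](C)C(O[Si](C)(C)C(C)(C)C)=CC[C@]2(C)[C@@H](CCC(C)=C)O1 | intermediate
11 | 1-propynyllithium | CC#C[Li] | starting material
12 | hydroxy ynone: C9 ketone bearing prop-1-ynyl, free (2R)-OH | CC#CC(=O)[C@H]1[C@@H](C)C(O[Si](C)(C)C(C)(C)C)=CC[C@]1(C)[C@H](O)CCC(C)=C | intermediate
13 | 2-O-acetyl ynone | CC#CC(=O)[C@H]1[C@@H](C)C(O[Si](C)(C)C(C)(C)C)=CC[C@]1(C)[C@H](OC(C)=O)CCC(C)=C | intermediate
14 | (9R)-propargylic alcohol | O[C@@H](C#CC)[C@H]1[C@@H](C)C(O[Si](C)(C)C(C)(C)C)=CC[C@]1(C)[C@H](OC(C)=O)CCC(C)=C | intermediate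
15 | 9-O-Boc carbonate of 14 | CC(C)(C)OC(=O)O[C@@H](C#CC)[C@H]1[C@@H](C)C(O[Si](C)(C)C(C)(C)C)=CC[C@]1(C)[C@H](OC(C)=O)CCC(C)=C | intermediate
16 | enone: C12 ketone, C13=C14 | CC(C)(C)OC(=O)O[C@@H](C#CC)[C@H]1[C@@H](C)C(=O)C=C[C@]1(C)[C@H](OC(C)=O)CCC(C)=C | intermediate
17 | (12S)-allylic alcohol (12-epi, OH β, cis to CH3-20) | CC(C)(C)OC(=O)O[C@@H](C#CC)[C@H]1[C@@H](C)[C@@H](O)C=C[C@]1(C)[C@H](OC(C)=O)CCC(C)=C | intermediate
18 | (12R)-formate | CC(C)(C)OC(=O)O[C@@H](C#CC)[C@H]1[C@@H](C)[C@H](OC=O)C=C[C@]1(C)[C@H](OC(C)=O)CCC(C)=C | intermediate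
19 | (12R)-allylic alcohol (OH α, trans to CH3-20) | CC(C)(C)OC(=O)O[C@@H](C#CC)[C@H]1[C@@H](C)[C@H](O)C=C[C@]1(C)[C@H](OC(C)=O)CCC(C)=C | intermediate
20 | (Z)-4-ethylidene-1,3-dioxolan-2-one: cyclic carbonate spanning O9 and O8, CH3-18 cis to O8 | C/C=C1\OC(=O)O[C@@H]1[C@H]2[C@@H](C)[C@H](O)C=C[C@]2(C)[C@H](OC(C)=O)CCC(C)=C | intermediate
21 | dilithium salt: C12 alkoxide and (Z)-C8 enolate, 9-OAc | C/C=C(\O[Li])[C@H](OC(C)=O)[C@H]1[C@@H](C)[C@H](O[Li])C=C[C@]1(C)[C@H](OC(C)=O)CCC(C)=C | intermediate
22 | (Z)-silyl enol ether: 8-OSiEt3 on C8=C17 (CH3-18 cis to O8), 9-OAc, 12-OSiEt3, 2-OAc | C/C=C(\O[Si](CC)(CC)CC)[C@H](OC(C)=O)[C@H]1[C@@H](C)[C@H](O[Si](CC)(CC)CC)C=C[C@]1(C)[C@H](OC(C)=O)CCC(C)=C | intermediate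
23 | (E)-but-2-enoyl chloride (crotonyl chloride) | C/C=C/C(Cl)=O | starting material
24 | vinylketene (buta-1,3-dien-1-one) | C=CC=C=O | intermediate
25 | cyclobutanone C19(=O)–C7H(vinyl)–C8(OSiEt3)–C17H(CH3), with vinyl, silyloxy and methyl all cis (7S,8S,17R) | C=C[C@@H]1C(=O)[C@H](C)[C@@]1(O[Si](CC)(CC)CC)[C@H](OC(C)=O)[C@H]2[C@@H](C)[C@H](O[Si](CC)(CC)CC)C=C[C@]2(C)[C@H](OC(C)=O)CCC(C)=C | intermediate
26 | γ-lactone (O between C19 and C7) with 7-vinyl group | C=C[C@@H]1OC(=O)[C@H](C)[C@@]1(O[Si](CC)(CC)CC)[C@H](OC(C)=O)[C@H]2[C@@H](C)[C@H](O[Si](CC)(CC)CC)C=C[C@]2(C)[C@H](OC(C)=O)CCC(C)=C | intermediate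
27 | 8,12-bis(triethylsilyl) ether of the target (ten-membered ring closed, 5Z) | CC(=O)O[C@@H]1[C@H]2[C@@H](C)[C@H](O[Si](CC)(CC)CC)C=C[C@]2(C)[C@H](OC(C)=O)CC/C(C)=C\[C@@H]2OC(=O)[C@H](C)[C@]21O[Si](CC)(CC)CC | intermediate
28 | CNP0222085.1 (1S,2R,5Z,7S,8S,9R,10S,11R,12R,17R) | CC(=O)O[C@@H]1[C@H]2[C@@H](C)[C@H](O)C=C[C@]2(C)[C@H](OC(C)=O)CC/C(C)=C\[C@@H]2OC(=O)[C@H](C)[C@]21O | target

Total step count: 18. Longest linear sequence: 18 steps (from 1).

Steps most likely to fail

1. Step 15 (key step). The hindered trisubstituted silyl enol ether may react too slowly, so that the ketene dimerises; silyl transfer within the zwitterion may give an open‑chain acylation product; or the ketene may add to the wrong enol ether face. Fallback, setting out from 22: the ketene is replaced by a far more electrophilic keteniminium ion. N,N-dimethylbut-3-enamide F1, made from but-3-enoic acid and dimethylamine, is converted with triflic anhydride and 2,4,6-trimethylpyridine into the N,N-dimethyl vinylketeniminium triflate F2. This adds across C8=C17 of 22 to give the cyclobutaniminium triflate F3, and aqueous bicarbonate hydrolysis of F3 returns to the route at 25.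

2. Step 17. Intermolecular cross‑metathesis may outrun closure of the strained ten‑membered ring, or the olefin may close with the E geometry. Fallback, setting out from 25: the ring is closed before the oxygen insertion. Ring‑closing metathesis of the 2‑vinylcyclobutanone, where C7 can still equilibrate through the enol so that the epimer able to cyclise is drained, gives the macrocyclic cyclobutanone F4. Baeyer–Villiger oxidation under the conditions of step 16 then returns to the route at 27.

3. Step 14. Methyllithium may add a second time to an acetate, the new acetyl group may migrate from O9 to the enolate oxygen, or enolate geometry may be lost before silylation. Fallback, setting out from 19: the acyl transfer is replaced by stepwise chemistry. Silylation of the 12‑hydroxyl (Et3SiCl, imidazole) gives the 12-O-triethylsilyl Boc carbonate F5. Gold‑catalysed cyclisation as in step 13 gives the silylated cyclic enol carbonate F6, and mild hydrolysis (water, cat. DBU, MeCN) with loss of CO2 gives the α-hydroxy ethyl ketone F7. Acetylation gives the α-acetoxy ethyl ketone F8, and soft enolisation on the ethyl side (Et3SiOTf, Et3N, CH2Cl2, −78 °C), which is known to give the (Z)‑silyl enol ether of α‑acyloxy ethyl ketones, returns to the route at 22.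

Further compounds

F1 | step 15 | N,N-dimethylbut-3-enamide | C=CCC(=O)N(C)C
F2 | step 15 | N,N-dimethyl vinylketeniminium triflate | C=CC=C=[N+](C)C.[O-]S(=O)(=O)C(F)(F)F
F3 | step 15 | cyclobutaniminium triflate corresponding to 25 (C19=N+(CH3)2) | C=C[C@@H]1C(=[N+](C)C)[C@H](C)[C@@]1(O[Si](CC)(CC)CC)[C@H](OC(C)=O)[C@H]2[C@@H](C)[C@H](O[Si](CC)(CC)CC)C=C[C@]2(C)[C@H](OC(C)=O)CCC(C)=C.[O-]S(=O)(=O)C(F)(F)F
F4 | step 17 | macrocyclic cyclobutanone (ten-membered ring closed, 5Z, C19 ketone bonded to C7) | CC(=O)O[C@@H]1[C@H]2[C@@H](C)[C@H](O[Si](CC)(CC)CC)C=C[C@]2(C)[C@H](OC(C)=O)CC/C(C)=C\[C@@H]2C(=O)[C@H](C)[C@]21O[Si](CC)(CC)CC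
F5 | step 14 | 12-O-triethylsilyl ether of 19 | CC(C)(C)OC(=O)O[C@@H](C#CC)[C@H]1[C@@H](C)[C@H](O[Si](CC)(CC)CC)C=C[C@]1(C)[C@H](OC(C)=O)CCC(C)=C
F6 | step 14 | 12-O-triethylsilyl ether of 20 | C/C=C1\OC(=O)O[C@@H]1[C@H]2[C@@H](C)[C@H](O[Si](CC)(CC)CC)C=C[C@]2(C)[C@H](OC(C)=O)CCC(C)=C
F7 | step 14 | α-hydroxy ethyl ketone (9-OH, C8 ketone, 12-OSiEt3) | CCC(=O)[C@H](O)[C@H]1[C@@H](C)[C@H](O[Si](CC)(CC)CC)C=C[C@]1(C)[C@H](OC(C)=O)CCC(C)=C
F8 | step 14 | α-acetoxy ethyl ketone (9-OAc, C8 ketone, 12-OSiEt3) | CCC(=O)[C@H](OC(C)=O)[C@H]1[C@@H](C)[C@H](O[Si](CC)(CC)CC)C=C[C@]1(C)[C@H](OC(C)=O)CCC(C)=C
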